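I watched one flask.

in all of them: substrate 20 mM

| flask | second nucleophile | solid first nucleophile | remark | time |
|---|---|---|---|---|
| Tuesday's | 40 mM | 14 mM | the very flask that is asked about, followed so far |  |
| flask | 40.0 mM | 14.0 mM |  | 6.0 d |
Tuesday's run (percent of the substrate charged)

| time / d | other capture product / % | target / % |
|---|---|---|
| 0.250 | 6.1 | 0 |
| 0.333 | 6.9 | 1.3 |
| 0.500 | 9.0 | 0.6 |
| 0.833 | 13.1 | 5.8 |
| 1.25 | 14.2 | 5.1 |
| 2.08 | 16.5 | 7.4 |
| 3.00 | 17.5 | 9.2 |

(readings scatter by 1 percentage point)
- at the start none of the solid first nucleophile is in solution
1. ratio of other capture product to target at 2.5 h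
2. ratio of other capture product to target at 20 h
3. ratio of other capture product to target at 6.0 d

1. The flask looked contradictory. By 3.00 d the other capture product had nearly stopped at 17.5%, yet that reading amounted to 8.75% of the second nucleophile charged. The target reading amounted to 13.1% of the smallest charge, the solid first nucleophile.

2. Taking the target reading from that smallest charge left 12.2 mM, solid or dissolved. I therefore reckoned neither nucleophile short and took the substrate to be the limiting reagent, although its charge was larger.

3. I let c(substrate) fall as exp(−t/τ). My time constant was 0.717 d: the last reading of the other capture product over its first slope, 6.1% in 0.250 d, which I called the substrate clock.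

4. The last reading came later than this clock, so I reckoned 1.52% of the substrate left then. With hardly any substrate left by this reckoning, I carried the ratio of the readings at 3.00 d, 1.90, forward to 6.0 d. I committed to no figure for the two earlier times.

5. The forecast gave 15 at 2.5 h, 3.1 at 20 h and 1.05 at 6.0 d, holding that the target “has not levelled off by day 3”, and its last figure stood below mine.

6. The flask gave 13.9, 2.97 and 1.97 at the same times.

    substrate → intermediate (k = 0.0630 h⁻¹)
    first nucleophile + intermediate → target (k = 390 M⁻¹ h⁻¹)
    second nucleophile + intermediate → other capture product (k = 68.0 M⁻¹ h⁻¹)
    intermediate → solvolysis product (k = 11.0 h⁻¹)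
    solid first nucleophile ⇌ first nucleophile, rate k5*(cs5 - [first nucleophile]) while solid is left; crystals form when [first nucleophile] > cs5 (solubility = 16.0 mM, k = 0.0270 h⁻¹)
    substrate + target → side product (k = 1.90 M⁻¹ h⁻¹)

7. For this flask the clock gives 0.0233% of the substrate charged at 6.0 d, and the flask held 0.0078%, with 92% of its second nucleophile. The neighbouring flask was charged with 68 mM of second nucleophile. The step from substrate to intermediate holds no second nucleophile, and I used the same clock and the same 0.0233% for the neighbouring flask. The neighbouring flask held 0.0081% of its substrate and 92% of its second nucleophile. It ended with 25.7% of other capture product, 7.77% of target and 63.6% of solvolysis product, and its ratio at 6.0 d was 3.30.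

The readings come from a simulation for an exercise; scatter was added.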